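**Strategy.** The flavan is cut on both sides of C2, the pyran-ring methine bonded to O1, C3 and C1′ of ring B: this carbon is brought in alone, as a carbenoid carbon that links a boron-bearing C3 to the ring B aryl group. In a single flask LiCHCl2 homologates a (+)-pinanediol α-benzyloxy boronic ester that already holds ring A, C4 and the C3 stereocentre, and the ring B Grignard reagent then displaces the second chloride, so C2–C3, C2–C1′ and the C2 stereocentre are made together while boron stays on C2 as a latent hydroxyl. Oxidation, fluoride release of the ring A phenol from its SEM ether and Mitsunobu inversion at C2 then close the 2,3-trans pyran ring.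

Key step: step 11

Abbreviations: SEM = 2-(trimethylsilyl)ethoxymethyl; ArA = 2-{2-[3-(benzyloxy)phenyl]ethyl}-4-methoxy-6-(SEM-oxy)phenyl (ring A aryl group, bonded through its C1); ArB = 4-(benzyloxy)-3,5-dimethoxyphenyl (ring B); (+)-pinanediol = (1S,2S,3R,5S)-pinane-2,3-diol, its boronic esters being 1,3,2-dioxaborolanes; flavan numbering (O1, C2, C3, C4, C1′) is used for the atoms of the target.

Remark: (+)-pinanediol boronic esters are taken to give the (αS)-α-chloro boronic ester with LiCHCl2/ZnCl2, as is established for this auxiliary. An acetal on the ring A phenol that needs acid for its removal would have to be cleaved beside the 4-alkoxybenzylic C2 carbinol, which acid ionises and closes without control, so a SEM ether, removed by fluoride, is used. Dichloromethyllithium 13 does not survive above about −65 °C and cannot be stored, so it is made from dichloromethane 12 and n-BuLi directly before each of the two homologations (steps 7 and 11).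

**Route**

Step 1
Reactants: 1 methyl 2,4-dihydroxy-6-methylbenzoate (methyl orsellinate)
Product: 2 methyl 2-hydroxy-4-methoxy-6-methylbenzoate
Conditions: MeI (1.05 equiv), K2CO3, acetone, rt
Reagents that add atoms: iodomethane, CI
Why: Williamson methylation should take place only at the free, more acidic 4-OH, because the 2-OH is held in a hydrogen bond to the ester carbonyl.

Step 2
Reactants: 2 methyl 2-hydroxy-4-methoxy-6-methylbenzoate
Product: 3 methyl 4-methoxy-2-methyl-6-(SEM-oxy)benzoate
Conditions: NaH, SEMCl, DMF, 0 °C → rt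
Reagents that add atoms: 2-(trimethylsilyl)ethoxymethyl chloride, C[Si](C)(C)CCOCCl
Why: Deprotonation of the chelated phenol and Williamson-type O-alkylation give an acetal ether that is stable to bases and organometallic reagents and can later be removed with fluoride.

Step 3
Reactants: 3 methyl 4-methoxy-2-methyl-6-(SEM-oxy)benzoate; 4 3-(benzyloxy)benzyl bromide
Product: 6 methyl 2-{2-[3-(benzyloxy)phenyl]ethyl}-4-methoxy-6-(SEM-oxy)benzoate, via benzylic lithium species 5 (not isolated)
Conditions: LiN(iPr)2, THF, −78 °C; then 4, −78 → 0 °C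
Reagents that add atoms: none
Why: Lateral lithiation of the ortho-toluate (the methyl group is acidified by the ortho ester) gives a benzylic anion that is alkylated by the benzylic bromide in an SN2 reaction, while the doubly flanked ester resists self-condensation in the cold.

Step 4
Reactants: 6 methyl 2-{2-[3-(benzyloxy)phenyl]ethyl}-4-methoxy-6-(SEM-oxy)benzoate
Product: 7 ArA-methanol (the benzylic alcohol ArA-CH2OH)
Conditions: LiAlH4, THF, 0 → 40 °C
Reagents that add atoms: none
Why: Hydride reduction of the ester gives the primary benzylic alcohol, and the ethers and the SEM acetal are inert to LiAlH4.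

Step 5
Reactants: 7 ArA-methanol
Product: 9 ArA-methyl chloride (the benzylic chloride ArA-CH2Cl), via mesylate 8 (not isolated)
Conditions: MsCl, Et3N, LiCl, THF, 0 °C → rt; crude product used at once
Reagents that add atoms: lithium chloride, [Li+].[Cl-]
Why: Sulfonylation under basic conditions followed by in situ SN2 displacement with chloride converts the alcohol to the chloride without acid, which the SEM group and the electron-rich benzylic position would not tolerate.

Step 6
Reactants: 9 ArA-methyl chloride; 10 bis[(+)-pinanediolato]diboron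
Product: 11 (+)-pinanediol ArA-methylboronate (ArA-CH2-B, the carbon being C4)
Conditions: Pd(dba)2 (3 mol%), P(4-MeOC6H4)3 (6 mol%), KOAc, toluene, 50 °C
Reagents that add atoms: none
Why: Miyaura borylation of a benzylic halide (oxidative addition to zerovalent palladium, acetate-assisted transmetalation with the diboron, reductive elimination) should install the chiral boronic ester directly.

Step 7
Reactants: 11 (+)-pinanediol ArA-methylboronate; 12 dichloromethane
Product: 15 (+)-pinanediol [(1S)-1-chloro-2-ArA-ethyl]boronate, via dichloromethyllithium 13 (not isolated), via dichloromethyl borate 14 (not isolated)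
Conditions: 12, n-BuLi, THF, −100 °C; then 11; ZnCl2, −100 °C → rt; crude product carried on
Reagents that add atoms: none
Why: Matteson homologation, in which LiCHCl2 adds to boron and ZnCl2 promotes the 1,2-shift of the benzyl group with loss of one chloride, the chiral diol ligand discriminating between the two diastereotopic chlorides so that the (S)-chloride should form.

Step 8
Reactants: 15 (+)-pinanediol [(1S)-1-chloro-2-ArA-ethyl]boronate
Product: 17 (+)-pinanediol [(1R)-1-(benzyloxy)-2-ArA-ethyl]boronate (the key-step precursor), via benzyloxy borate 16 (not isolated)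
Conditions: BnOH, n-BuLi, THF, −78 → 0 °C; then 15, THF/DMSO, 0 °C → rt
Reagents that add atoms: benzyl alcohol (used as LiOCH2Ph), OCc1ccccc1
Why: Lithium benzyloxide adds to boron and the benzyloxy group shifts from boron to carbon with inversion (Matteson substitution), which turns the (S)-chloride into the (R)-α-benzyloxy boronic ester and so sets C3.

Step 9
Reactants: 18 4-bromo-2,6-dimethoxyphenol
Product: 19 2-(benzyloxy)-5-bromo-1,3-dimethoxybenzene
Conditions: BnBr, K2CO3, DMF, 60 °C
Reagents that add atoms: benzyl bromide, BrCc1ccccc1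
Why: Williamson benzylation of the phenoxide, which the two flanking methoxy groups slow but do not prevent in DMF.

Step 10
Reactants: 19 2-(benzyloxy)-5-bromo-1,3-dimethoxybenzene
Product: 20 ArB-magnesium bromide (THF solution, titrated)
Conditions: Mg turnings, I2 (cat.), THF, 40 °C
Reagents that add atoms: magnesium, [Mg]
Why: Grignard formation by magnesium insertion into the aryl bromide, the ether groups being tolerated.

Step 11
Reactants: 17 (+)-pinanediol [(1R)-1-(benzyloxy)-2-ArA-ethyl]boronate; 12 dichloromethane; 20 ArB-magnesium bromide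
Product: 24 (+)-pinanediol [(1S,2S)-2-(benzyloxy)-1-ArB-3-ArA-propyl]boronate, via dichloromethyl borate 21 (not isolated), via α-chloro boronic ester 22 (not isolated), via aryl borate 23 (not isolated)
Conditions: 12, n-BuLi, THF, −100 °C (13 generated anew, as in step 7); then 17; ZnCl2 (2 equiv), −100 °C → rt; then 20 (in excess over ZnCl2), −78 °C → rt
Reagents that add atoms: none
Why: Dichloromethyllithium 13, generated anew from 12 exactly as in step 7, adds to the boron of 17 to give borate 21, and on warming with ZnCl2 the C3 carbon shifts from boron to the dichloromethyl carbon with retention at C3 and loss of one chloride (22); Grignard reagent 20 then forms borate 23, in which ring B shifts from boron to C2 anti to the remaining chloride, that is with inversion. The closest known reaction type is the iterative Matteson homologation of pinanediol α-alkoxy boronic esters followed by Grignard displacement of the α-chloride. No ring is closed: the step forms C2–C3 and C2–C1′ and leaves boron on C2 as a masked hydroxyl. The new C2 stereocentre is controlled by the (+)-pinanediol ligand, which together with ZnCl2 selects the chloride that leaves and so fixes the (1S)-chloride, and the stereospecific inversion by the aryl group converts this into the (1S)-benzylic boronic ester. The step needs the two 1,2-shifts to win over loss of benzyloxide from C3 (β to boron in 23) and over chloride-induced epimerisation of 22; forming both borates cold, ZnCl2 as chloride scavenger and an excess of an aryl nucleophile without ortho substituents should secure this. C3 takes no part in bond breaking and keeps its configuration.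

Step 12
Reactants: 24 (+)-pinanediol [(1S,2S)-2-(benzyloxy)-1-ArB-3-ArA-propyl]boronate
Product: 25 (1S,2S)-2-(benzyloxy)-1-ArB-3-ArA-propan-1-ol
Conditions: 30% H2O2, aq. NaOH, THF, 0 °C → rt
Reagents that add atoms: hydrogen peroxide, OO
Why: Oxidation of the C–B bond, in which hydroperoxide adds to boron and C2 shifts from boron to oxygen with retention, should give the (1S)-carbinol and release the auxiliary while the ethers and the SEM group stay untouched by base.

Step 13
Reactants: 25 (1S,2S)-2-(benzyloxy)-1-ArB-3-ArA-propan-1-ol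
Product: 26 2-[(2S,3S)-2-(benzyloxy)-3-ArB-3-hydroxypropyl]-3-{2-[3-(benzyloxy)phenyl]ethyl}-5-methoxyphenol
Conditions: Bu4NF, ethylenediamine, THF/DMPU, 60 °C
Reagents that add atoms: none
Why: Fluoride attacks silicon and the SEM group fragments to ethene, formaldehyde (trapped by the diamine so that it cannot hydroxymethylate the electron-rich phenoxide) and the phenoxide, so the acid-sensitive C2 carbinol never meets acid.

Step 14
Reactants: 26 2-[(2S,3S)-2-(benzyloxy)-3-ArB-3-hydroxypropyl]-3-{2-[3-(benzyloxy)phenyl]ethyl}-5-methoxyphenol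
Product: 27 (2R,3S)-3-(benzyloxy)-2-ArB-5-{2-[3-(benzyloxy)phenyl]ethyl}-7-methoxychroman
Conditions: PPh3, DIAD, THF, 0 °C → rt
Reagents that add atoms: none
Why: Intramolecular Mitsunobu etherification, in which the C2 alcohol is activated as its alkoxyphosphonium ion and displaced by the ring A phenol in a 6-exo-tet SN2 closure with inversion, (S) to (R), should place ArB and the C3 benzyloxy group trans, the C3 oxygen being blocked so that only the phenol can close.

Step 15
Reactants: 27 (2R,3S)-3-(benzyloxy)-2-ArB-5-{2-[3-(benzyloxy)phenyl]ethyl}-7-methoxychroman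
Product: 28 (2R,3S)-2-(4-hydroxy-3,5-dimethoxyphenyl)-5-[2-(3-hydroxyphenyl)ethyl]-7-methoxychroman-3-ol (target)
Conditions: H2 (1 atm), Pd(OH)2/C, EtOAc/MeOH, rt
Reagents that add atoms: none
Why: Catalytic hydrogenolysis should remove the two aryl benzyl ethers and the C3 benzyl ether, while the cyclic benzylic C2–O1 bond of flavan-3-ols is known to survive these conditions and no stereocentre is touched.

**Compound list**

1 | methyl 2,4-dihydroxy-6-methylbenzoate (methyl orsellinate) | COC(=O)c1c(C)cc(O)cc1O | starting material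
2 | methyl 2-hydroxy-4-methoxy-6-methylbenzoate | COC(=O)c1c(C)cc(OC)cc1O | intermediate
3 | methyl 4-methoxy-2-methyl-6-{[2-(trimethylsilyl)ethoxy]methoxy}benzoate | COC(=O)c1c(C)cc(OC)cc1OCOCC[Si](C)(C)C | intermediate
4 | 3-(benzyloxy)benzyl bromide | BrCc1cccc(OCc2ccccc2)c1 | starting material
5 | benzylic lithium species of 3, lithiated at the 2-methyl group (not isolated) | [Li]Cc1cc(OC)cc(OCOCC[Si](C)(C)C)c1C(=O)OC | intermediate
6 | methyl 2-{2-[3-(benzyloxy)phenyl]ethyl}-4-methoxy-6-{[2-(trimethylsilyl)ethoxy]methoxy}benzoate | COC(=O)c1c(CCc2cccc(OCc3ccccc3)c2)cc(OC)cc1OCOCC[Si](C)(C)C | intermediate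
7 | ArA-methanol, (2-{2-[3-(benzyloxy)phenyl]ethyl}-4-methoxy-6-(SEM-oxy)phenyl)methanol | OCc1c(CCc2cccc(OCc3ccccc3)c2)cc(OC)cc1OCOCC[Si](C)(C)C | intermediate
8 | methanesulfonate of 7 (not isolated) | CS(=O)(=O)OCc1c(CCc2cccc(OCc3ccccc3)c2)cc(OC)cc1OCOCC[Si](C)(C)C | intermediate
9 | ArA-methyl chloride, 2-{2-[3-(benzyloxy)phenyl]ethyl}-4-methoxy-6-(SEM-oxy)benzyl chloride | ClCc1c(CCc2cccc(OCc3ccccc3)c2)cc(OC)cc1OCOCC[Si](C)(C)C | intermediate
10 | bis[(+)-pinanediolato]diboron | B1(O[C@]2(C)[C@H](O1)C[C@@H]3C[C@H]2C3(C)C)B4O[C@]5(C)[C@H](O4)C[C@@H]6C[C@H]5C6(C)C | starting material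
11 | (+)-pinanediol ArA-methylboronate | COc1cc(CCc2cccc(OCc3ccccc3)c2)c(CB2O[C@]3(C)[C@H](O2)C[C@@H]4C[C@H]3C4(C)C)c(OCOCC[Si](C)(C)C)c1 | intermediate
12 | dichloromethane | ClCCl | starting material
13 | dichloromethyllithium (not isolated) | [Li]C(Cl)Cl | intermediate
14 | lithium dichloromethyl borate formed from 11 and 13 (not isolated) | [Li+].COc1cc(CCc2cccc(OCc3ccccc3)c2)c(C[B-]2(C(Cl)Cl)O[C@]3(C)[C@H](O2)C[C@@H]4C[C@H]3C4(C)C)c(OCOCC[Si](C)(C)C)c1 | intermediate
15 | (+)-pinanediol [(1S)-1-chloro-2-ArA-ethyl]boronate | COc1cc(CCc2cccc(OCc3ccccc3)c2)c(C[C@@H](Cl)B2O[C@]3(C)[C@H](O2)C[C@@H]4C[C@H]3C4(C)C)c(OCOCC[Si](C)(C)C)c1 | intermediate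
16 | lithium benzyloxy borate formed from 15 and LiOCH2Ph (not isolated) | [Li+].COc1cc(CCc2cccc(OCc3ccccc3)c2)c(C[C@@H](Cl)[B-]2(OCc3ccccc3)O[C@]3(C)[C@H](O2)C[C@@H]4C[C@H]3C4(C)C)c(OCOCC[Si](C)(C)C)c1 | intermediate
17 | (+)-pinanediol [(1R)-1-(benzyloxy)-2-ArA-ethyl]boronate (key-step precursor) | COc1cc(CCc2cccc(OCc3ccccc3)c2)c(C[C@H](OCc2ccccc2)B2O[C@]3(C)[C@H](O2)C[C@@H]4C[C@H]3C4(C)C)c(OCOCC[Si](C)(C)C)c1 | intermediate
18 | 4-bromo-2,6-dimethoxyphenol | COc1cc(Br)cc(OC)c1O | starting material
19 | 2-(benzyloxy)-5-bromo-1,3-dimethoxybenzene | COc1cc(Br)cc(OC)c1OCc1ccccc1 | intermediate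
20 | 4-(benzyloxy)-3,5-dimethoxyphenylmagnesium bromide | COc1cc([Mg]Br)cc(OC)c1OCc1ccccc1 | intermediate
21 | lithium dichloromethyl borate formed from 17 and 13 (not isolated) | [Li+].COc1cc(CCc2cccc(OCc3ccccc3)c2)c(C[C@H](OCc2ccccc2)[B-]2(C(Cl)Cl)O[C@]3(C)[C@H](O2)C[C@@H]4C[C@H]3C4(C)C)c(OCOCC[Si](C)(C)C)c1 | intermediate
22 | (+)-pinanediol [(1S,2S)-2-(benzyloxy)-1-chloro-3-ArA-propyl]boronate (not isolated) | COc1cc(CCc2cccc(OCc3ccccc3)c2)c(C[C@H](OCc2ccccc2)[C@@H](Cl)B2O[C@]3(C)[C@H](O2)C[C@@H]4C[C@H]3C4(C)C)c(OCOCC[Si](C)(C)C)c1 | intermediate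
23 | bromomagnesium aryl borate formed from 22 and 20 (not isolated) | Br[Mg+].COc1cc(CCc2cccc(OCc3ccccc3)c2)c(C[C@H](OCc2ccccc2)[C@@H](Cl)[B-]2(c3cc(OC)c(OCc4ccccc4)c(OC)c3)O[C@]3(C)[C@H](O2)C[C@@H]4C[C@H]3C4(C)C)c(OCOCC[Si](C)(C)C)c1 | intermediate
24 | (+)-pinanediol [(1S,2S)-2-(benzyloxy)-1-ArB-3-ArA-propyl]boronate (key-step product) | COc1cc(CCc2cccc(OCc3ccccc3)c2)c(C[C@H](OCc2ccccc2)[C@H](c2cc(OC)c(OCc3ccccc3)c(OC)c2)B2O[C@]3(C)[C@H](O2)C[C@@H]4C[C@H]3C4(C)C)c(OCOCC[Si](C)(C)C)c1 | intermediate
25 | (1S,2S)-2-(benzyloxy)-1-ArB-3-ArA-propan-1-ol | COc1cc(CCc2cccc(OCc3ccccc3)c2)c(C[C@H](OCc2ccccc2)[C@H](c2cc(OC)c(OCc3ccccc3)c(OC)c2)O)c(OCOCC[Si](C)(C)C)c1 | intermediate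
26 | 2-[(2S,3S)-2-(benzyloxy)-3-ArB-3-hydroxypropyl]-3-{2-[3-(benzyloxy)phenyl]ethyl}-5-methoxyphenol | COc1cc(CCc2cccc(OCc3ccccc3)c2)c(C[C@H](OCc2ccccc2)[C@H](c2cc(OC)c(OCc3ccccc3)c(OC)c2)O)c(O)c1 | intermediate
27 | (2R,3S)-3-(benzyloxy)-2-[4-(benzyloxy)-3,5-dimethoxyphenyl]-5-{2-[3-(benzyloxy)phenyl]ethyl}-7-methoxychroman | COc1cc(CCc2cccc(OCc3ccccc3)c2)c2c(c1)O[C@H](c1cc(OC)c(OCc3ccccc3)c(OC)c1)[C@@H](OCc1ccccc1)C2 | intermediate
28 | (2R,3S)-2-(4-hydroxy-3,5-dimethoxyphenyl)-5-[2-(3-hydroxyphenyl)ethyl]-7-methoxychroman-3-ol | COc1cc(CCc2cccc(O)c2)c2c(c1)O[C@H](c1cc(OC)c(O)c(OC)c1)[C@@H](O)C2 | target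

**Step count and risks**

Total step count: 15. Longest linear sequence: 13 steps (steps 1–8, then 11–15); the ring B branch (steps 9 and 10) joins at step 11.

Steps most likely to fail:

1. Step 11 (key step). Once the second borate has formed, loss of benzyloxide from C3 can outrun the 1,2-shift of the aryl group. The α-chloro boronic ester can also epimerise under chloride while it waits in the zinc-containing mixture for the Grignard reagent. Fallback: the sequence is stopped after the ZnCl2 stage and 22 is isolated by aqueous work-up. Buffered oxidation (H2O2, NaHCO3, THF/H2O, 0 °C) cleaves the C–B bond, and the resulting chlorohydrin loses HCl to give (2S)-2-(benzyloxy)-3-ArA-propanal F1. Grignard reagent 20 is then added to F1 in CH2Cl2/Et2O at −78 °C with MgBr2·OEt2. Under chelation control (magnesium bridging the carbonyl and benzyloxy oxygens, attack from the face of the C3 hydrogen) this should give the syn carbinol 25. The fallback sets out from 22 and comes back to the route at 25, so the second half of step 11 and step 12 are replaced by carbonyl addition.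

2. Step 14. The alkoxyphosphonium ion at C2 can ionise, because the 4-benzyloxy group of ring B stabilises the benzylic cation. Closure then loses its strict inversion, or a proton is lost from C3 instead. Since C3 is untouched, such leakage would cost diastereomeric purity and not enantiomeric purity. Fallback: the cation is used on purpose. Phenol 26 is treated with catalytic p-TsOH in CH2Cl2 at 0 °C, so that the ring closes through the benzylic cation under the known preference of flavan-3-ols for the 2,3-trans arrangement, and the cis isomer is removed by chromatography. The fallback sets out from 26 and comes back at 27; it forms no compound outside the list (F0).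

3. Step 6. The electron-rich benzylic chloride can ionise and alkylate itself before oxidative addition, and slow transmetalation of the doubly ortho-substituted benzylpalladium species with the bulky diboron would favour homocoupling. Fallback without halide and without palladium: alcohol 7 is oxidised with MnO2 (CH2Cl2, rt) to ArA-carbaldehyde F2 and condensed with tosylhydrazide (MeOH, rt) to the tosylhydrazone F3. Base-induced reductive borylation (B2pin2, NaH, MeOH, toluene, 110 °C; diazo formation, 1,2-boryl shift with loss of N2, protodeboronation of one boryl group) gives pinacol ArA-methylboronate F4. Transesterification with (+)-pinanediol (Et2O, rt, pinacol washed out with water) gives 11. The fallback sets out from 7 and comes back at 11.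

Further compounds
F1 | step 11 | (2S)-2-(benzyloxy)-3-ArA-propanal | COc1cc(CCc2cccc(OCc3ccccc3)c2)c(C[C@H](OCc2ccccc2)C=O)c(OCOCC[Si](C)(C)C)c1
F0 | step 14 | none | none
F2 | step 6 | ArA-carbaldehyde, 2-{2-[3-(benzyloxy)phenyl]ethyl}-4-methoxy-6-(SEM-oxy)benzaldehyde | O=Cc1c(CCc2cccc(OCc3ccccc3)c2)cc(OC)cc1OCOCC[Si](C)(C)C
F3 | step 6 | (E)-N-tosylhydrazone of F2 | Cc1ccc(cc1)S(=O)(=O)N/N=C/c1c(CCc2cccc(OCc3ccccc3)c2)cc(OC)cc1OCOCC[Si](C)(C)C
F4 | step 6 | pinacol ArA-methylboronate | COc1cc(CCc2cccc(OCc3ccccc3)c2)c(CB2OC(C)(C)C(C)(C)O2)c(OCOCC[Si](C)(C)C)c1
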